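(The earlier runs and the new flask are simulated on assumed constants; noise was put on by code.)

**The question.** Alder, the flask in question, has been followed to 3.00 min and must be told at 8.0 min; oak, run earlier, carried more protic impurity at the same enzyme loading.

| setting | alder | oak | flask |
|---|---|---|---|
| starting material | 0.10 M | 0.10 M | 0.10 M |
| protic impurity | 0.010 M | 0.015 M | 0.0100 M |
| enzyme | 0.05 mol% | 0.05 mol% | 0.05 mol% |
| remark | the very flask that is asked about, followed so far | run made earlier |  |
| time |  |  | 8.0 min |

| run | time / min | product / % | quenched substrate / % |
|---|---|---|---|
| alder | 0.167 | 11 | 0 |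
| alder | 0.500 | 26 | 1 |
| alder | 0.833 | 39 | 3 |
| alder | 1.33 | 54 | 5 |
| alder | 2.00 | 65 | 3 |
| alder | 2.50 | 72 | 0 |
| alder | 3.00 | 73 | 3 |
| oak | 0.833 | 38 | 6 |
| oak | 1.50 | 54 | 4 |
| oak | 2.50 | 68 | 6 |
| oak | 3.00 | 77 | 5 |
| oak | 4.00 | 85 | 8 |
| oak | 5.00 | 84 | 4 |
| oak | 6.00 | 89 | 5 |

(standard deviation of a reading: 2 percentage points)

1. the product in the flask at 8.0 min, as a percentage of the starting material charged
2. the quenched substrate in the flask at 8.0 min, as a percentage of the starting material charged



**The books.** You keep books on the starting material: each mole ends as product, as quenched substrate, or still unreacted.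

**Unreacted entry.** Alder's last reading leaves 24.0% unaccounted for, a time constant of 2.10 min, so my own reckoning leaves 2.22% at 8.0 min.

**Quenched entry.** Follow one molecule of protic impurity: I take it to decay pseudo-first-order, with the starting material curve as its clock. The enzyme runs that clock, because oak holds 89% product against 5% quenched substrate at 6.00 min. Product at 0.833 min also reads 39% in alder and 38% in oak. Oak's last 3 quenched readings, each scattered by 2 percentage points, average 37.8% of its impurity charge: this is the spent share, the part of an impurity charge that I take to end quenched at this enzyme loading and this charge of starting material.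

**Closing alder.** In my reckoning, quenched substrate in alder comes to 3.78%, so product takes the remaining 94.0%.

**The forecast.** It says 90% product and 2.5% quenched substrate, noting that “Quenched substrate shows no steady growth”. Both figures lie below mine.

**The result.** Alder gives 93.8% product and 4.77% quenched substrate, against my 94.0% and 3.78%, and the forecast stands within its margins. For alder, 0.0214 M is the nearest protic impurity charge above the present one at which the quenched answer has moved by 5 points.

    starting material + enzyme → product + enzyme, rate k1*[starting material]*[enzyme]/(1 + ([starting material]/Km1) + ([product]/Kp1)) (0.288 M, 0.139 M, k = 271 M⁻¹ s⁻¹)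
    starting material + protic impurity → quenched substrate (k = 0.0620 M⁻¹ s⁻¹)

**The neighbour.** A neighbouring flask is charged with 0.0060 M of protic impurity. The same 37.8% puts it at 2.27% quenched substrate, and that flask gives 2.91%. It keeps 51% of its impurity, against 52% in alder, and makes 95.5% product.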